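**Retrosynthetic overview**
- The target is reached by global desilylation of a fully silylated 5-deoxyflavanone. Its C5–H comes from a 5-O-triflate, so the 5-oxygen of a bought 5-hydroxyflavanone serves as a handle and is then deleted.
- Key disconnection C8–C1'': tandem [3,3]/[3,3] shift (aromatic Claisen to C6, then Cope to C8) of a 5-O-[(Z)-allyl] ether. Two chair transition states hand the allyl unit over with its connectivity and Z geometry intact.
- The 5-O-allyl ether comes from Mitsunobu coupling of 7,3',4'-tris-O-silyl (2S)-eriodictyol with a (Z)-allylic alcohol.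
- The (Z)-alcohol comes from syn-carbocupration of a γ-silyloxy ynoate followed by ester reduction.
- No ring is built: rings A, B and C and the C2 stereocentre are bought intact in (2S)-eriodictyol.

Assumption: the purchased (2S)-eriodictyol (CAS 552-58-9, citrus-derived) is essentially enantiopure; ee is checked by chiral HPLC on receipt.

TBS = tert-butyldimethylsilyl. Flavanone numbering: O1, C2, C3, C4=O, ring A positions 5–8, ring B primed.

**Step 1**
Reactants: 1 tert-butyldimethyl(prop-2-yn-1-yloxy)silane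
Product: 3 ethyl 4-[(tert-butyldimethylsilyl)oxy]but-2-ynoate, via lithium acetylide 2 (not isolated)
Conditions: n-BuLi, THF, −78 °C; then ClCO2Et, −78 → 0 °C
Reagents that add atoms: ethyl chloroformate, CCOC(=O)Cl
Why: Deprotonation of the terminal alkyne and C-acylation of the lithium acetylide by the chloroformate (acetylide acylation) give the ynoate, the silyl ether being inert.

**Step 2**
Reactants: 3 ethyl 4-[(tert-butyldimethylsilyl)oxy]but-2-ynoate
Product: 5 ethyl (2Z)-4-[(tert-butyldimethylsilyl)oxy]-3-methylbut-2-enoate, via vinylcuprate 4 (not isolated)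
Conditions: Me2CuLi (from CuI + 2 MeLi), THF, −78 °C; then sat. aq NH4Cl at −78 °C
Reagents that add atoms: lithium dimethylcuprate, [Li+].C[Cu-]C (made in the flask from methyllithium, [Li]C, and CuI)
Why: Conjugate syn-carbocupration of the ynoate and cold protonation with retention place the new methyl trans and the CH2OTBS group cis to the ester, which fixes the Z geometry of the future side chain.

**Step 3**
Reactants: 5 ethyl (2Z)-4-[(tert-butyldimethylsilyl)oxy]-3-methylbut-2-enoate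
Product: 7 (2Z)-4-[(tert-butyldimethylsilyl)oxy]-3-methylbut-2-en-1-ol, via enal 6 (not isolated)
Conditions: i-Bu2AlH (2.3 equiv), CH2Cl2, −78 → −20 °C; aq KNaC4H4O6 work-up
Reagents that add atoms: none
Why: 1,2-Reduction of the enoate by i-Bu2AlH passes through the enal to the allylic alcohol at low temperature without touching the alkene geometry or the silyl ether.

**Step 4**
Reactants: 8 (2S)-eriodictyol [(2S)-5,7,3',4'-tetrahydroxyflavanone]
Product: 9 (2S)-5-hydroxy-7,3',4'-tris[(tert-butyldimethylsilyl)oxy]flavanone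
Conditions: TBSCl (3.3 equiv), imidazole (7 equiv), DMF, 0 °C → rt
Reagents that add atoms: tert-butyldimethylsilyl chloride, CC(C)(C)[Si](C)(C)Cl
Why: Imidazole-mediated silylation caps the three free phenols while the 5-OH, locked in a hydrogen bond to the C4 carbonyl, stays free, and the weak base does not open ring C, so C2 stays S.

**Step 5**
Reactants: 9 (2S)-5-hydroxy-7,3',4'-tris[(tert-butyldimethylsilyl)oxy]flavanone; 7 (2Z)-4-[(tert-butyldimethylsilyl)oxy]-3-methylbut-2-en-1-ol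
Product: 10 (2S)-5-{[(2Z)-4-[(tert-butyldimethylsilyl)oxy]-3-methylbut-2-en-1-yl]oxy}-7,3',4'-tris[(tert-butyldimethylsilyl)oxy]flavanone
Conditions: PPh3, DIAD, THF, 0 °C → rt
Reagents that add atoms: none
Why: Mitsunobu etherification of the chelated phenol at the primary allylic carbon (SN2, no allylic transposition) runs under near-neutral conditions, so the C2 centre and the Z alkene are both kept.

**Step 6**
Reactants: 10 (2S)-5-{[(2Z)-4-[(tert-butyldimethylsilyl)oxy]-3-methylbut-2-en-1-yl]oxy}-7,3',4'-tris[(tert-butyldimethylsilyl)oxy]flavanone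
Product: 13 (2S)-5-hydroxy-8-[(2Z)-4-[(tert-butyldimethylsilyl)oxy]-3-methylbut-2-en-1-yl]-7,3',4'-tris[(tert-butyldimethylsilyl)oxy]flavanone, via ortho-dienone 11 (not isolated), via para-dienone 12 (not isolated)
Conditions: Eu(fod)3 (10 mol %), acid-free CHCl3, 60 °C, sealed tube
Reagents that add atoms: none
Why: A Lewis-acid-accelerated aromatic Claisen rearrangement to C6 is followed by a Cope rearrangement to C8 and enolisation (para-Claisen–Cope, the known behaviour of 5-O-prenyl flavanones), and the two successive chair [3,3] shifts return the allyl unit with its original connectivity and Z geometry while C2 is not involved.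

**Step 7**
Reactants: 13 (2S)-5-hydroxy-8-[(2Z)-4-[(tert-butyldimethylsilyl)oxy]-3-methylbut-2-en-1-yl]-7,3',4'-tris[(tert-butyldimethylsilyl)oxy]flavanone
Product: 14 (2S)-8-[(2Z)-4-[(tert-butyldimethylsilyl)oxy]-3-methylbut-2-en-1-yl]-7,3',4'-tris[(tert-butyldimethylsilyl)oxy]-4-oxoflavan-5-yl trifluoromethanesulfonate
Conditions: Tf2O, pyridine, CH2Cl2, −20 → 0 °C
Reagents that add atoms: trifluoromethanesulfonic anhydride, O=S(=O)(OS(=O)(=O)C(F)(F)F)C(F)(F)F
Why: O-Sulfonylation of the only free (chelated) phenol gives the aryl triflate needed to delete the 5-oxygen, and pyridine at low temperature does not open ring C.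

**Step 8**
Reactants: 14 (2S)-8-[(2Z)-4-[(tert-butyldimethylsilyl)oxy]-3-methylbut-2-en-1-yl]-7,3',4'-tris[(tert-butyldimethylsilyl)oxy]-4-oxoflavan-5-yl trifluoromethanesulfonate
Product: 15 (2S)-8-[(2Z)-4-[(tert-butyldimethylsilyl)oxy]-3-methylbut-2-en-1-yl]-7,3',4'-tris[(tert-butyldimethylsilyl)oxy]flavanone
Conditions: Pd(OAc)2 (5 mol %), dppp (5 mol %), Et3SiH, DMF, 60 °C
Reagents that add atoms: none
Why: Oxidative addition of the electron-poor aryl triflate to zerovalent palladium, hydride transfer from the silane and reductive elimination replace OTf by H (Pd-catalysed triflate hydrogenolysis) under non-basic conditions that spare the alkene, the silyl ethers and C2.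

**Step 9**
Reactants: 15 (2S)-8-[(2Z)-4-[(tert-butyldimethylsilyl)oxy]-3-methylbut-2-en-1-yl]-7,3',4'-tris[(tert-butyldimethylsilyl)oxy]flavanone
Product: 16 (2S)-2-(3,4-dihydroxyphenyl)-7-hydroxy-8-[(2Z)-4-hydroxy-3-methylbut-2-en-1-yl]-2,3-dihydro-4H-chromen-4-one (CNP0205253.2)
Conditions: TBAF (4.5 equiv), AcOH (5 equiv), THF, 0 °C → rt; work-up at pH 5
Reagents that add atoms: none
Why: Fluoride cleaves all four Si–O bonds (global desilylation) while the acetic acid buffer keeps the phenols protonated, so ring C does not open and C2 stays S.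

**Compound list**
1 | tert-butyldimethyl(prop-2-yn-1-yloxy)silane | C#CCO[Si](C)(C)C(C)(C)C | starting material
2 | lithium acetylide of 1 | [Li]C#CCO[Si](C)(C)C(C)(C)C | intermediate
3 | ethyl 4-[(tert-butyldimethylsilyl)oxy]but-2-ynoate | CCOC(=O)C#CCO[Si](C)(C)C(C)(C)C | intermediate
4 | lithium methyl[(E)-1-ethoxycarbonyl-2-methyl-3-(TBS-oxy)prop-1-enyl]cuprate (Cu cis to the new methyl) | CCOC(=O)/C([Cu-]C)=C(/C)CO[Si](C)(C)C(C)(C)C.[Li+] | intermediate
5 | ethyl (2Z)-4-[(tert-butyldimethylsilyl)oxy]-3-methylbut-2-enoate | CCOC(=O)/C=C(/C)CO[Si](C)(C)C(C)(C)C | intermediate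
6 | (2Z)-4-[(tert-butyldimethylsilyl)oxy]-3-methylbut-2-enal | O=C/C=C(/C)CO[Si](C)(C)C(C)(C)C | intermediate
7 | (2Z)-4-[(tert-butyldimethylsilyl)oxy]-3-methylbut-2-en-1-ol | OC/C=C(/C)CO[Si](C)(C)C(C)(C)C | intermediate
8 | (2S)-eriodictyol | Oc1cc(O)c2c(c1)O[C@H](c1ccc(O)c(O)c1)CC2=O | starting material
9 | (2S)-5-hydroxy-7,3',4'-tris(TBS-oxy)flavanone | CC(C)(C)[Si](C)(C)Oc1cc(O)c2c(c1)O[C@H](c1ccc(O[Si](C)(C)C(C)(C)C)c(O[Si](C)(C)C(C)(C)C)c1)CC2=O | intermediate
10 | (2S)-5-{[(2Z)-4-(TBS-oxy)-3-methylbut-2-en-1-yl]oxy}-7,3',4'-tris(TBS-oxy)flavanone | CC(C)(C)[Si](C)(C)Oc1cc(OC/C=C(/C)CO[Si](C)(C)C(C)(C)C)c2c(c1)O[C@H](c1ccc(O[Si](C)(C)C(C)(C)C)c(O[Si](C)(C)C(C)(C)C)c1)CC2=O | intermediate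
11 | (2S)-6-[1-(TBS-oxy)-2-methylbut-3-en-2-yl]-7,3',4'-tris(TBS-oxy)flavan-4,5(6H)-dione (ortho-dienone; C6 and the quaternary carbon are transient and left undefined) | C=CC(C)(CO[Si](C)(C)C(C)(C)C)C1C(O[Si](C)(C)C(C)(C)C)=CC2=C(C1=O)C(=O)C[C@@H](c1ccc(O[Si](C)(C)C(C)(C)C)c(O[Si](C)(C)C(C)(C)C)c1)O2 | intermediate
12 | (2S)-8-[(2Z)-4-(TBS-oxy)-3-methylbut-2-en-1-yl]-7,3',4'-tris(TBS-oxy)flavan-4,5(8H)-dione (para-dienone; C8 transient, undefined) | C/C(=C/CC1C(O[Si](C)(C)C(C)(C)C)=CC(=O)C2=C1O[C@H](c1ccc(O[Si](C)(C)C(C)(C)C)c(O[Si](C)(C)C(C)(C)C)c1)CC2=O)CO[Si](C)(C)C(C)(C)C | intermediate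
13 | (2S)-5-hydroxy-8-[(2Z)-4-(TBS-oxy)-3-methylbut-2-en-1-yl]-7,3',4'-tris(TBS-oxy)flavanone | C/C(=C/Cc1c(O[Si](C)(C)C(C)(C)C)cc(O)c2c1O[C@H](c1ccc(O[Si](C)(C)C(C)(C)C)c(O[Si](C)(C)C(C)(C)C)c1)CC2=O)CO[Si](C)(C)C(C)(C)C | intermediate
14 | 5-O-triflate of 13 | C/C(=C/Cc1c(O[Si](C)(C)C(C)(C)C)cc(OS(=O)(=O)C(F)(F)F)c2c1O[C@H](c1ccc(O[Si](C)(C)C(C)(C)C)c(O[Si](C)(C)C(C)(C)C)c1)CC2=O)CO[Si](C)(C)C(C)(C)C | intermediate
15 | (2S)-8-[(2Z)-4-(TBS-oxy)-3-methylbut-2-en-1-yl]-7,3',4'-tris(TBS-oxy)flavanone | C/C(=C/Cc1c(O[Si](C)(C)C(C)(C)C)ccc2c1O[C@H](c1ccc(O[Si](C)(C)C(C)(C)C)c(O[Si](C)(C)C(C)(C)C)c1)CC2=O)CO[Si](C)(C)C(C)(C)C | intermediate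
16 | (2S)-2-(3,4-dihydroxyphenyl)-7-hydroxy-8-[(2Z)-4-hydroxy-3-methylbut-2-en-1-yl]-2,3-dihydro-4H-chromen-4-one | C/C(=C/Cc1c(O)ccc2c1O[C@H](c1ccc(O)c(O)c1)CC2=O)CO | target

**Totals**
Total step count: 9. Longest linear sequence: 8 steps (steps 1, 2, 3, 5, 6, 7, 8, 9).

**Steps most likely to fail, with fallbacks**

Step 6 (tandem Claisen–Cope). The risks are arrest at C6 (tautomerisation of 11 before the Cope step), partial Z → E leakage if the europium-promoted shift becomes ionic, and return of 9 by dealkylation. The fallback sets out from 9 and comes back at 16.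
- The 5-oxygen is deleted first, as in steps 7 and 8 (Tf2O/pyridine, then Pd(OAc)2/dppp/Et3SiH). This gives the 5-O-triflate of 9 F1 and then (2S)-7,3',4'-tris(TBS-oxy)flavanone F2.
- The most labile silyl ether, on O7 para to the carbonyl, is removed with one equivalent of Et3N·3HF in MeCN at 0 °C to give (2S)-7-hydroxy-3',4'-bis(TBS-oxy)flavanone F3.
- Pd(PPh3)4-catalysed opening of 2-methyl-2-vinyloxirane by this phenol at the tertiary carbon gives (2S)-7-[(1-hydroxy-2-methylbut-3-en-2-yl)oxy]-3',4'-bis(TBS-oxy)flavanone F4. Its ether carbon is a diastereomer pair that is erased in the next operation.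
- A single ortho [3,3] shift (Eu(fod)3, CHCl3, 60 °C) then delivers the chain to C8, the position favoured by bond fixation in 7-oxygenated chromanones. It gives (2S)-7-hydroxy-8-[(2Z)-4-hydroxy-3-methylbut-2-en-1-yl]-3',4'-bis(TBS-oxy)flavanone F5.
- This single shift is not stereospecific, so F5 must be separated from its E isomer by preparative HPLC; the fallback cures the regiochemical failure but not the geometric one.
- The conditions of step 9 convert F5 into 16.

Step 5 (Mitsunobu at the chelated 5-OH). The risks are low conversion of the hydrogen-bonded phenol and some SN2' ether. The fallback sets out from 7 and 9 and comes back at 10.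
- Alcohol 7 is converted with CBr4/PPh3 (CH2Cl2, −20 °C) into tert-butyl{[(2Z)-4-bromo-2-methylbut-2-en-1-yl]oxy}dimethylsilane F6.
- Phenol 9 is O-alkylated with F6 under silver assistance (Ag2O, CH2Cl2, rt, dark). This is a non-basic Williamson-type alkylation that does not endanger C2 and gives 10.

Step 8 (triflate hydrogenolysis). The risks are slow hydride transfer at the peri-hindered triflate and silyl scrambling by the Et3SiOTf formed. The fallback sets out from 14 and comes back at 15.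
- Miyaura borylation (PdCl2(dppf), bis(pinacolato)diboron, KOAc, dioxane, 80 °C) gives the 5-(pinacolboronate) analogue of 15 F7.
- Its C–B bond, ortho to the carbonyl, is cleaved by protodeboronation (AcOH–H2O, THF, 50 °C) to give 15.

**Further compounds**
F1 | step 6 | (2S)-7,3',4'-tris(TBS-oxy)-4-oxoflavan-5-yl trifluoromethanesulfonate | CC(C)(C)[Si](C)(C)Oc1cc(OS(=O)(=O)C(F)(F)F)c2c(c1)O[C@H](c1ccc(O[Si](C)(C)C(C)(C)C)c(O[Si](C)(C)C(C)(C)C)c1)CC2=O
F2 | step 6 | (2S)-7,3',4'-tris(TBS-oxy)flavanone | CC(C)(C)[Si](C)(C)Oc1ccc2c(c1)O[C@H](c1ccc(O[Si](C)(C)C(C)(C)C)c(O[Si](C)(C)C(C)(C)C)c1)CC2=O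
F3 | step 6 | (2S)-7-hydroxy-3',4'-bis(TBS-oxy)flavanone | Oc1ccc2c(c1)O[C@H](c1ccc(O[Si](C)(C)C(C)(C)C)c(O[Si](C)(C)C(C)(C)C)c1)CC2=O
F4 | step 6 | (2S)-7-[(1-hydroxy-2-methylbut-3-en-2-yl)oxy]-3',4'-bis(TBS-oxy)flavanone (ether carbon undefined) | C=CC(C)(CO)Oc1ccc2c(c1)O[C@H](c1ccc(O[Si](C)(C)C(C)(C)C)c(O[Si](C)(C)C(C)(C)C)c1)CC2=O
F5 | step 6 | (2S)-7-hydroxy-8-[(2Z)-4-hydroxy-3-methylbut-2-en-1-yl]-3',4'-bis(TBS-oxy)flavanone | C/C(=C/Cc1c(O)ccc2c1O[C@H](c1ccc(O[Si](C)(C)C(C)(C)C)c(O[Si](C)(C)C(C)(C)C)c1)CC2=O)CO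
F6 | step 5 | tert-butyl{[(2Z)-4-bromo-2-methylbut-2-en-1-yl]oxy}dimethylsilane | BrC/C=C(/C)CO[Si](C)(C)C(C)(C)C
F7 | step 8 | (2S)-8-[(2Z)-4-(TBS-oxy)-3-methylbut-2-en-1-yl]-5-(4,4,5,5-tetramethyl-1,3,2-dioxaborolan-2-yl)-7,3',4'-tris(TBS-oxy)flavanone | C/C(=C/Cc1c(O[Si](C)(C)C(C)(C)C)cc(B3OC(C)(C)C(C)(C)O3)c2c1O[C@H](c1ccc(O[Si](C)(C)C(C)(C)C)c(O[Si](C)(C)C(C)(C)C)c1)CC2=O)CO[Si](C)(C)C(C)(C)C
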